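**Retrosynthetic overview**
1. Target ⇐ oxidation of the C1 alcohol ⇐ hydroxyl-directed epoxidation ⇐ 1,2-reduction of a 6-angeloyloxy-2-methylcyclohex-2-enone; the C1 hydroxyl relays the oxirane onto the face of the C5 side chain.
2. C6–O ⇐ enolate hydroxylation anti to the C5 substituent, then angelate; the side-chain silyl ether is exchanged for acetate.
3. Cyclohexenone ⇐ 3-alkenylcyclobutanone + propyne: two-carbon ring expansion by nickel insertion into a ring C–C bond, which sets C5.
4. Cyclobutanone ⇐ 3-bromocyclobutanone + side-chain alkenyl bromide (reductive sp3–sp2 coupling); side chain ⇐ 2-bromoacrolein + allyl (asymmetric allylboration) + 2-methylbut-2-ene (cross-metathesis).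
5. Ring order: four-membered ring bought → six-membered carbocycle (step 5) → oxirane (step 10).

Assumption: 2-bromoacrolein and 3-bromocyclobutan-1-one are taken as catalogue compounds.
Notation: ring positions are numbered as in the target ketone (C1 carbonyl, C2 methyl-bearing carbon, C3, C4, C5 side-chain carbon, C6 angelate carbon). TBS = tert-butyldimethylsilyl. NHC* = bulky C2-symmetric imidazol-2-ylidene with N-[2,6-bis(1-phenylethyl)-4-methylphenyl] groups (all four stereocentres of like configuration) on an acenaphthene-fused backbone, made from its imidazolium chloride and KOtBu.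

**Step 1**
Reactants: 1 2-bromoprop-2-enal (2-bromoacrolein); 2 allylmagnesium bromide
Product: 5 (3S)-2-bromohexa-1,5-dien-3-ol, via B-allyldiisopinocampheylborane 3 (not isolated), via homoallyl diisopinocampheylborinate 4 (not isolated)
Conditions: (−)-Ipc2BOMe [from (+)-α-pinene], Et2O, 0 °C; then 1, −78 °C; then NaOH, H2O2, 0 → 25 °C
Reagents that add atoms: none
Why: Brown allylboration through a closed Zimmerman–Traxler chair in which the isopinocampheyl groups of the (+)-α-pinene-derived reagent steer allyl transfer to the Si face of the aldehyde, setting the side-chain carbinol carbon as S, after which the borinate is cleaved oxidatively.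

**Step 2**
Reactants: 5 (3S)-2-bromohexa-1,5-dien-3-ol; 6 2-methylbut-2-ene
Product: 7 (3S)-2-bromo-6-methylhepta-1,5-dien-3-ol
Conditions: second-generation Grubbs catalyst RuCl2(=CHPh)(PCy3)(H2IMes) (3 mol %), excess 6, CH2Cl2, 40 °C
Reagents that add atoms: none
Why: Olefin cross-metathesis exchanges the terminal monosubstituted alkene for the trisubstituted prenyl-type alkene, while the 2-bromo-1-alkene is too hindered and electron-poor to engage the ruthenium alkylidene and no stereocentre is touched.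

**Step 3**
Reactants: 7 (3S)-2-bromo-6-methylhepta-1,5-dien-3-ol
Product: 8 (3S)-2-bromo-3-(TBS-oxy)-6-methylhepta-1,5-diene
Conditions: TBSCl, imidazole, DMF, 25 °C
Reagents that add atoms: tert-butyldimethylsilyl chloride, CC(C)(C)[Si](C)(C)Cl
Why: Standard silylation; unlike an acetate, the silyl ether neither ionises nor β-eliminates under the low-valent nickel conditions of steps 4 and 5 and is inert to the amide base of step 6.

**Step 4**
Reactants: 8 (3S)-2-bromo-3-(TBS-oxy)-6-methylhepta-1,5-diene; 9 3-bromocyclobutan-1-one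
Product: 10 3-[(3S)-3-(TBS-oxy)-6-methylhepta-1,5-dien-2-yl]cyclobutan-1-one
Conditions: NiBr2·glyme (10 mol %), 4,4′-di-tert-butyl-2,2′-bipyridine (12 mol %), Mn powder, DMA, 25 °C
Reagents that add atoms: none
Why: Nickel-catalysed reductive cross-electrophile coupling in which the alkenyl bromide adds oxidatively to low-valent nickel, the secondary bromide enters as the 3-oxocyclobutyl radical and reductive elimination forms the sp2–sp3 bond under base-free conditions that avoid HBr loss from 9; the ring carbon formed lies on a local mirror plane, so no new stereocentre arises.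

**Step 5**
Reactants: 10 3-[(3S)-3-(TBS-oxy)-6-methylhepta-1,5-dien-2-yl]cyclobutan-1-one; 11 propyne
Product: 12 (5R)-5-[(3S)-3-(TBS-oxy)-6-methylhepta-1,5-dien-2-yl]-2-methylcyclohex-2-en-1-one
Conditions: Ni(cod)2 (10 mol %), NHC*·HCl (12 mol %), KOtBu (12 mol %), toluene, 60 °C, propyne (3 equiv) added slowly as a THF solution; the ligand is used as whichever enantiomer gives the 5R epimer
Reagents that add atoms: none
Why: Proposed new method: a zerovalent nickel complex of the bulky chiral carbene couples the carbonyl of 10 with propyne by oxidative cyclisation in which the large ligand keeps the alkyne methyl away from nickel (C–C bond at the internal alkyne carbon), the spiro oxanickelacyclopentene then undergoes strain-driven β-carbon elimination of one of the two diastereotopic ring C–C bonds under ligand control (this choice sets C5 as R), and sp3–sp2 reductive elimination closes the 2-methylcyclohex-2-enone; the closest known reaction type is the nickel-catalysed formal [4+2] insertion of internal alkynes into cyclobutanones together with ligand-size-controlled regiochemistry in nickel aldehyde–alkyne couplings, whereas a terminal alkyne with methyl-proximal regiochemistry in an intermolecular desymmetrising mode is untested.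

**Step 6**
Reactants: 12 (5R)-5-[(3S)-3-(TBS-oxy)-6-methylhepta-1,5-dien-2-yl]-2-methylcyclohex-2-en-1-one
Product: 14 (5S,6S)-5-[(3S)-3-(TBS-oxy)-6-methylhepta-1,5-dien-2-yl]-6-hydroxy-2-methylcyclohex-2-en-1-one, via sodium dienolate 13 (not isolated)
Conditions: NaN(SiMe3)2, THF, −78 °C; then 2-(benzenesulfonyl)-3-phenyloxaziridine, −78 °C; then AcOH
Reagents that add atoms: 2-(benzenesulfonyl)-3-phenyloxaziridine (Davis oxaziridine), O=S(=O)(c1ccccc1)N1OC1c1ccccc1
Why: Kinetic deprotonation at C6 gives the cross-conjugated dienolate and Davis enolate hydroxylation delivers oxygen anti to the adjacent bulky C5 substituent, setting C6 as S (5,6-trans, both groups equatorial; the C5 descriptor changes from R to S only through the new priority order).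

**Step 7**
Reactants: 14 (5S,6S)-5-[(3S)-3-(TBS-oxy)-6-methylhepta-1,5-dien-2-yl]-6-hydroxy-2-methylcyclohex-2-en-1-one; 15 angelic acid [(Z)-2-methylbut-2-enoic acid]
Product: 17 (5S,6S)-5-[(3S)-3-(TBS-oxy)-6-methylhepta-1,5-dien-2-yl]-2-methyl-6-[(Z)-2-methylbut-2-enoyloxy]cyclohex-2-en-1-one, via mixed anhydride 16 (not isolated)
Conditions: 15, 2,4,6-trichlorobenzoyl chloride, Et3N, toluene, 25 °C; then 14, 75 °C
Reagents that add atoms: none
Why: Yamaguchi-type esterification in which the alcohol attacks only the unhindered angeloyl carbonyl of the mixed anhydride, and leaving out a nucleophilic catalyst keeps the Z geometry, while C6 already sits in its thermodynamically preferred trans arrangement.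

**Step 8**
Reactants: 17 (5S,6S)-5-[(3S)-3-(TBS-oxy)-6-methylhepta-1,5-dien-2-yl]-2-methyl-6-[(Z)-2-methylbut-2-enoyloxy]cyclohex-2-en-1-one
Product: 19 (5S,6S)-5-[(3S)-3-acetoxy-6-methylhepta-1,5-dien-2-yl]-2-methyl-6-[(Z)-2-methylbut-2-enoyloxy]cyclohex-2-en-1-one, via desilylated alcohol 18 (not isolated)
Conditions: Bu4NF, AcOH (1:1), THF, 0 → 25 °C; then Ac2O, Et3N, DMAP (cat.), 0 °C
Reagents that add atoms: acetic anhydride, CC(=O)OC(C)=O
Why: Acetic-acid-buffered fluoride desilylation spares the base-sensitive α-acyloxy ketone and the angelate, and the liberated allylic alcohol is acetylated in the same flask by standard acylation without breaking its C–O bond, so its S configuration is retained.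

**Step 9**
Reactants: 19 (5S,6S)-5-[(3S)-3-acetoxy-6-methylhepta-1,5-dien-2-yl]-2-methyl-6-[(Z)-2-methylbut-2-enoyloxy]cyclohex-2-en-1-one
Product: 20 (1S,5S,6S)-5-[(3S)-3-acetoxy-6-methylhepta-1,5-dien-2-yl]-2-methyl-6-[(Z)-2-methylbut-2-enoyloxy]cyclohex-2-en-1-ol
Conditions: NaBH4, CeCl3·7H2O, MeOH, −78 → −40 °C
Reagents that add atoms: none
Why: Luche reduction gives clean 1,2-addition, with axial hydride delivery on the half-chair that holds the C5 and C6 substituents equatorial, so the C1 hydroxyl ends pseudo-equatorial (1S), cis to the C5 side chain and trans to the C6 ester, while esters and isolated alkenes are inert.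

**Step 10**
Reactants: 20 (1S,5S,6S)-5-[(3S)-3-acetoxy-6-methylhepta-1,5-dien-2-yl]-2-methyl-6-[(Z)-2-methylbut-2-enoyloxy]cyclohex-2-en-1-ol
Product: 21 (1R,2R,3S,5S,6S)-5-[(3S)-3-acetoxy-6-methylhepta-1,5-dien-2-yl]-2,3-epoxy-2-methyl-6-[(Z)-2-methylbut-2-enoyloxy]cyclohexan-1-ol (hydroxyl, oxirane and side chain on one face, angelate on the other)
Conditions: VO(acac)2 (5 mol %), t-BuOOH (anhydrous, in decane), CH2Cl2, 0 → 25 °C
Reagents that add atoms: tert-butyl hydroperoxide, CC(C)(C)OO
Why: Hydroxyl-directed vanadium-catalysed epoxidation delivers the peroxide oxygen from the vanadium alkoxide to the same face of the adjacent C2=C3 bond, setting C2 and C3 with the oxirane cis to the C5 side chain (a direct nucleophilic epoxidation of the enone would give the trans isomer), and alkenes lacking a free allylic hydroxyl are not oxidised.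

**Step 11**
Reactants: 21 (1R,2R,3S,5S,6S)-5-[(3S)-3-acetoxy-6-methylhepta-1,5-dien-2-yl]-2,3-epoxy-2-methyl-6-[(Z)-2-methylbut-2-enoyloxy]cyclohexan-1-ol
Product: 22 (2S,3S,5S,6S)-5-[(3S)-3-acetoxy-6-methylhepta-1,5-dien-2-yl]-2,3-epoxy-2-methyl-6-[(Z)-2-methylbut-2-enoyloxy]cyclohexan-1-one (CNP0125636.1)
Conditions: Dess–Martin periodinane, pyridine, CH2Cl2, 0 → 25 °C
Reagents that add atoms: none
Why: Dess–Martin oxidation of the secondary alcohol under buffered, non-epimerising conditions leaves the oxirane, both esters and all stereocentres intact and gives the target.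

**Compound list**
1 | 2-bromoprop-2-enal (2-bromoacrolein) | C=C(Br)C=O | starting material
2 | allylmagnesium bromide | C=CC[Mg]Br | starting material
3 | B-allyldiisopinocampheylborane, (+)-α-pinene series | C=CCB([C@H]1[C@H](C)[C@H]2C[C@@H](C1)C2(C)C)[C@H]1[C@H](C)[C@H]2C[C@@H](C1)C2(C)C | intermediate
4 | (3S)-2-bromohexa-1,5-dien-3-yl diisopinocampheylborinate | C=C(Br)[C@H](CC=C)OB([C@H]1[C@H](C)[C@H]2C[C@@H](C1)C2(C)C)[C@H]1[C@H](C)[C@H]2C[C@@H](C1)C2(C)C | intermediate
5 | (3S)-2-bromohexa-1,5-dien-3-ol | C=C(Br)[C@@H](O)CC=C | intermediate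
6 | 2-methylbut-2-ene | CC=C(C)C | starting material
7 | (3S)-2-bromo-6-methylhepta-1,5-dien-3-ol | C=C(Br)[C@@H](O)CC=C(C)C | intermediate
8 | (3S)-2-bromo-3-(tert-butyldimethylsilyloxy)-6-methylhepta-1,5-diene | C=C(Br)[C@H](CC=C(C)C)O[Si](C)(C)C(C)(C)C | intermediate
9 | 3-bromocyclobutan-1-one | O=C1CC(Br)C1 | starting material
10 | 3-[(3S)-3-(tert-butyldimethylsilyloxy)-6-methylhepta-1,5-dien-2-yl]cyclobutan-1-one | C=C([C@H](CC=C(C)C)O[Si](C)(C)C(C)(C)C)C1CC(=O)C1 | intermediate
11 | propyne | CC#C | starting material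
12 | (5R)-5-[(3S)-3-(tert-butyldimethylsilyloxy)-6-methylhepta-1,5-dien-2-yl]-2-methylcyclohex-2-en-1-one | C=C([C@H](CC=C(C)C)O[Si](C)(C)C(C)(C)C)[C@@H]1CC=C(C)C(=O)C1 | intermediate
13 | sodium dienolate of 12 (O–Na on C1, C1=C6 and C2=C3) | C=C([C@H](CC=C(C)C)O[Si](C)(C)C(C)(C)C)[C@@H]1CC=C(C)C([O-])=C1.[Na+] | intermediate
14 | (5S,6S)-5-[(3S)-3-(tert-butyldimethylsilyloxy)-6-methylhepta-1,5-dien-2-yl]-6-hydroxy-2-methylcyclohex-2-en-1-one | C=C([C@H](CC=C(C)C)O[Si](C)(C)C(C)(C)C)[C@@H]1CC=C(C)C(=O)[C@H]1O | intermediate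
15 | angelic acid, (Z)-2-methylbut-2-enoic acid | C/C=C(/C)C(=O)O | starting material
16 | (Z)-2-methylbut-2-enoic 2,4,6-trichlorobenzoic anhydride | C/C=C(/C)C(=O)OC(=O)c1c(Cl)cc(Cl)cc1Cl | intermediate
17 | (5S,6S)-5-[(3S)-3-(tert-butyldimethylsilyloxy)-6-methylhepta-1,5-dien-2-yl]-2-methyl-6-[(Z)-2-methylbut-2-enoyloxy]cyclohex-2-en-1-one | C=C([C@H](CC=C(C)C)O[Si](C)(C)C(C)(C)C)[C@@H]1CC=C(C)C(=O)[C@H]1OC(=O)/C(C)=C\C | intermediate
18 | (5S,6S)-5-[(3S)-3-hydroxy-6-methylhepta-1,5-dien-2-yl]-2-methyl-6-[(Z)-2-methylbut-2-enoyloxy]cyclohex-2-en-1-one | C=C([C@H](CC=C(C)C)O)[C@@H]1CC=C(C)C(=O)[C@H]1OC(=O)/C(C)=C\C | intermediate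
19 | (5S,6S)-5-[(3S)-3-acetoxy-6-methylhepta-1,5-dien-2-yl]-2-methyl-6-[(Z)-2-methylbut-2-enoyloxy]cyclohex-2-en-1-one | C=C([C@H](CC=C(C)C)OC(C)=O)[C@@H]1CC=C(C)C(=O)[C@H]1OC(=O)/C(C)=C\C | intermediate
20 | (1S,5S,6S)-5-[(3S)-3-acetoxy-6-methylhepta-1,5-dien-2-yl]-2-methyl-6-[(Z)-2-methylbut-2-enoyloxy]cyclohex-2-en-1-ol | C=C([C@H](CC=C(C)C)OC(C)=O)[C@@H]1CC=C(C)[C@H](O)[C@H]1OC(=O)/C(C)=C\C | intermediate
21 | (1R,2R,3S,5S,6S)-5-[(3S)-3-acetoxy-6-methylhepta-1,5-dien-2-yl]-2,3-epoxy-2-methyl-6-[(Z)-2-methylbut-2-enoyloxy]cyclohexan-1-ol | C=C([C@H](CC=C(C)C)OC(C)=O)[C@@H]1C[C@@H]2O[C@]2(C)[C@H](O)[C@H]1OC(=O)/C(C)=C\C | intermediate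
22 | (2S,3S,5S,6S)-5-[(3S)-3-acetoxy-6-methylhepta-1,5-dien-2-yl]-2,3-epoxy-2-methyl-6-[(Z)-2-methylbut-2-enoyloxy]cyclohexan-1-one | C=C([C@H](CC=C(C)C)OC(C)=O)[C@@H]1C[C@@H]2O[C@]2(C)C(=O)[C@H]1OC(=O)/C(C)=C\C | target

**Step count and risks**
Total steps: 11. Longest linear sequence: 11 (steps 1 to 11; compounds 9, 11 and 15 are bought).

Most likely to fail, first: step 5 (the proposed nickel ring expansion). Propyne may oligomerise, insert with the opposite regiochemistry (3-methyl enone) or give poor selection between the two ring bonds. The fallback uses known chemistry, sets out from 8 and comes back at 12. Miyaura borylation of 8 (PdCl2(dppf), bis(pinacolato)diboron, KOAc, dioxane, 80 °C) gives the alkenyl pinacol boronate F3. Rhodium-catalysed asymmetric conjugate addition of F3 (Rh(acac)(C2H4)2, (R)-BINAP, aqueous dioxane, 100 °C) to racemic 6-methylcyclohex-2-en-1-one F4 gives the 3-alkenyl-6-methylcyclohexanone F5, with C5 set by the catalyst and the methyl-bearing carbon as an inconsequential mixture. Thermodynamic silylation (Me3SiCl, Et3N, DMF, 80 °C) gives the trimethylsilyl enol ether F6, and Saegusa–Ito dehydrogenation (Pd(OAc)2, MeCN) gives 12.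

Second: step 4. 3-Bromocyclobutanone may lose HBr to cyclobutenone, and the hindered alkenyl bromide may homocouple. The fallback sets out from 8 and comes back at 10. 3-Oxocyclobutane-1-carboxylic acid F1 is esterified with N-hydroxyphthalimide (N,N′-diisopropylcarbodiimide, CH2Cl2) to the redox-active ester F2, which undergoes nickel-catalysed decarboxylative reductive alkenylation with 8 (NiBr2·glyme, 4,4′-di-tert-butyl-2,2′-bipyridine, Zn, DMA) to give 10.

Third: step 9. The facial outcome on the 6-acyloxy enone has less precedent than on the parent system, and the C6 ester could migrate to the new C1 hydroxyl; the oxirane configuration depends on this step. The fallback sets out from 12 and comes back at 22. The epoxide is installed before any ester is present, following the carvone to cis-carveol to cis-epoxide pattern. Luche reduction of 12 gives the cis allylic alcohol F7, directed epoxidation (VO(acac)2, t-BuOOH) gives the epoxy alcohol F8, and Dess–Martin oxidation gives the cis-epoxy ketone F9. Enolate hydroxylation as in step 6, anti to both the oxirane and the side chain, gives the 6-hydroxy epoxy ketone F10, and angeloylation as in step 7 gives the silyl-protected angelate F11. Desilylation (Bu4NF, AcOH) to the free side-chain alcohol F12 and acetylation as in step 8 give 22.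

**Further compounds**
F1 | step 4 | 3-oxocyclobutane-1-carboxylic acid (bought) | O=C1CC(C1)C(=O)O
F2 | step 4 | 1,3-dioxoisoindolin-2-yl 3-oxocyclobutane-1-carboxylate | O=C1CC(C1)C(=O)ON1C(=O)c2ccccc2C1=O
F3 | step 5 | tert-butyldimethyl{[(3S)-6-methyl-2-(4,4,5,5-tetramethyl-1,3,2-dioxaborolan-2-yl)hepta-1,5-dien-3-yl]oxy}silane | C=C([C@H](CC=C(C)C)O[Si](C)(C)C(C)(C)C)B1OC(C)(C)C(C)(C)O1
F4 | step 5 | 6-methylcyclohex-2-en-1-one, racemic (bought) | CC1CCC=CC1=O
F5 | step 5 | 5-[(3S)-3-(tert-butyldimethylsilyloxy)-6-methylhepta-1,5-dien-2-yl]-2-methylcyclohexan-1-one, 5R, C2 epimer mixture | C=C([C@H](CC=C(C)C)O[Si](C)(C)C(C)(C)C)[C@@H]1CCC(C)C(=O)C1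
F6 | step 5 | trimethylsilyl enol ether of F5 (C1=C2, 5R) | C=C([C@H](CC=C(C)C)O[Si](C)(C)C(C)(C)C)[C@@H]1CCC(C)=C(O[Si](C)(C)C)C1
F7 | step 9 | (1R,5R)-5-[(3S)-3-(tert-butyldimethylsilyloxy)-6-methylhepta-1,5-dien-2-yl]-2-methylcyclohex-2-en-1-ol | C=C([C@H](CC=C(C)C)O[Si](C)(C)C(C)(C)C)[C@@H]1CC=C(C)[C@H](O)C1
F8 | step 9 | (1R,2R,3S,5S)-5-[(3S)-3-(tert-butyldimethylsilyloxy)-6-methylhepta-1,5-dien-2-yl]-2,3-epoxy-2-methylcyclohexan-1-ol | C=C([C@H](CC=C(C)C)O[Si](C)(C)C(C)(C)C)[C@@H]1C[C@@H]2O[C@]2(C)[C@H](O)C1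
F9 | step 9 | (2S,3S,5R)-5-[(3S)-3-(tert-butyldimethylsilyloxy)-6-methylhepta-1,5-dien-2-yl]-2,3-epoxy-2-methylcyclohexan-1-one | C=C([C@H](CC=C(C)C)O[Si](C)(C)C(C)(C)C)[C@@H]1C[C@@H]2O[C@]2(C)C(=O)C1
F10 | step 9 | (2S,3S,5S,6S)-5-[(3S)-3-(tert-butyldimethylsilyloxy)-6-methylhepta-1,5-dien-2-yl]-2,3-epoxy-6-hydroxy-2-methylcyclohexan-1-one | C=C([C@H](CC=C(C)C)O[Si](C)(C)C(C)(C)C)[C@@H]1C[C@@H]2O[C@]2(C)C(=O)[C@H]1O
F11 | step 9 | (2S,3S,5S,6S)-5-[(3S)-3-(tert-butyldimethylsilyloxy)-6-methylhepta-1,5-dien-2-yl]-2,3-epoxy-2-methyl-6-[(Z)-2-methylbut-2-enoyloxy]cyclohexan-1-one | C=C([C@H](CC=C(C)C)O[Si](C)(C)C(C)(C)C)[C@@H]1C[C@@H]2O[C@]2(C)C(=O)[C@H]1OC(=O)/C(C)=C\C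
F12 | step 9 | (2S,3S,5S,6S)-2,3-epoxy-5-[(3S)-3-hydroxy-6-methylhepta-1,5-dien-2-yl]-2-methyl-6-[(Z)-2-methylbut-2-enoyloxy]cyclohexan-1-one | C=C([C@H](CC=C(C)C)O)[C@@H]1C[C@@H]2O[C@]2(C)C(=O)[C@H]1OC(=O)/C(C)=C\C
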